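The numbers were chosen freely; the result is computed.

Four vessels, one step.

    substrate + reagent + catalyst → catalyst + product (k1 = 7700 M⁻² s⁻¹)

| setting | north-west | east | north | north-east |
|---|---|---|---|---|
| substrate | 0.050 M | 0.050 M | 0.050 M (fed, over 40.0 s) | 0.050 M |
| reagent | 0.800 equiv | 0.800 equiv | 0.800 equiv | 0.800 equiv |
| catalyst | 0.1 mol% | 0.1 mol% | 0.1 mol% | 0.1 mol% |
| remark | a single well-mixed tank run continuously and read at steady state, 50 s in it on average | a closed flask charged with all of it at once and left for 50 s | all but substrate at the start; substrate goes in evenly over 40.0 s, the run ends at 50 s | one stirred flow tank at steady state, fed with the mixture as stated, mean residence time 150 s |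
| time |  | 50 s | 50 s |  |

* the set-up with the highest amount of product at the outlet or at the end, in percent of the substrate put in ("none" if the first two lie within 2 percentage points) (north-west / east / north / north-east / none)
* amount of product at the outlet or at the end, in percent of the substrate put in, north-west
* amount of product at the outlet or at the end, in percent of the substrate put in, east
* amount of product at the outlet or at the end, in percent of the substrate put in, north
* amount of product at the outlet or at the end, in percent of the substrate put in, north-east

- the stated concentrations are those of everything mixed, before any reaction; amounts are the same in each set-up
- the feed brings no volume worth counting
- run time (east): 50 s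

I let x be the product as a fraction of the substrate charge. Each unit of product uses one of substrate and one of reagent, so 1 − x of the substrate remains and e − x of the reagent, with e = 0.800. The reagent, charged at less than the substrate, is the limiting reagent. The catalyst comes back unchanged, so it stays at 0.0500 mM, and the fraction made per second is

dx/dt = (1 − x)(e − x) / T

Here T = 51.9 s, which I call the reaction clock: one over the rate constant times the catalyst concentration times the substrate charge.

The north-west tank and the east flask look nearly the same, with one charge and a time t of 50 s each, on average in the north-west tank. In the tank, what is made per second equals what leaves, x/t, and the rate is that of the outlet mixture. In the closed flask the rate falls along the run, and integrating gives the second line: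

north-west: x = (t/T)(1 − x)(e − x), so x = 31.7 %

east: x = e(1 − E)/(1 − eE), with E = exp(−(1 − e)t/T), so x = 41.2 %

The north-west tank runs throughout at 41.2 % of the starting rate. The east flask averages 53.5 % of it, so the flask ends ahead of the tank.

The forecast names north-east, with 31.7 % for north-west, 41.2 % for east, 29.8 % for north and 48 % for north-east. Its grounds for the long tank: “it has three times the residence time, which outweighs its mixing penalty”.

The simulation puts north-east first at 48.0 %, then east at 41.2 %, north-west at 31.7 % and north at 29.7 %. The north-west tank holds its mixture on average for 0.963 clocks and the north-east tank for 2.89 clocks. At its outlet the north-east tank runs at 20.8 % of the starting rate, about half of the north-west tank's 41.2 %, and its product stands 16 percentage points above that of the north-west tank.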